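The earlier runs and the new flask stem from a simulated flask for an exercise, noise included.

The beta run was what I had, and I read its two hands separately, each against its own half of the charge.

- beta: left-handed substrate 0.10 M; right-handed substrate 0.10 M; partner 0.15 M; precatalyst 50 µM; impurity 8.9 µM; run made earlier
- flask: left-handed substrate 0.050 M; partner 0.150 M; precatalyst 50 µM; impurity 8.9 µM; right-handed substrate 0.050 M; time 4.0 h

- beta (time / min: left-handed product / %, right-handed product / %): 6.00: 6.4, 2.8; 15.0: 12.7, 6.8; 30.0: 20.3, 12.7; 50.0: 26.3, 15.4

(each reading ± 0.5 percentage points)

- partner is single-handed; left-handed substrate and right-handed substrate are mirror images of each other, charged as a racemate, each of them at the stated concentration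
- an excess is below zero if the other one leads
- the handed part of partner does not stay in what it makes, so the products of the two hands are mirror images too

1. left-handed product and right-handed product together, in percent of the left-handed substrate and right-handed substrate charged together, at 4.0 h
2. excess of left-handed product over right-handed product in the product at 4.0 h
3. whether the exchange between left-handed substrate and right-handed substrate keeps pace with the reaction: how far the product's excess at 4.0 h gets from its value without exchange to its value with instant exchange (above 80% keeps pace, below 20% hardly takes part, else lags behind)

At 50.0 min in the beta run, the left-handed substrate stood at 47.4% of its own charge and the right-handed substrate at 69.2%. That gave mean lifetimes of 67.0 min and 136 min. Both hands draw on one partner, so however [partner] falls, these two clocks keep one ratio, provided neither hand turns into the other. I called the second lifetime over the first s, 2.03, the selectivity factor: the fraction left of the left-handed substrate equals the fraction left of the right-handed substrate raised to the power s. The beta readings at 15.0 min and 30.0 min gave 2.00 and 1.78, with no trend I could trust, so I reckoned the flask without exchange between the two hands and expected that exchange there hardly takes part.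

I took as dose the time multiplied by [partner] midway between its charge and its end, with 0.108 M for beta up to 50.0 min and 0.100 M for the flask with its substrates taken as used up, so the flask gets 4.43 times the beta dose. So I expected 19.6% of the flask's right-handed substrate left and 3.66% of its left-handed substrate, each of its own charge, which gives a yield of 88.4% and an excess of 9.02%.

The forecast said 88%, 16% and lags behind, on the ground that “modest exchange over 4 h seems most likely”.

The flask gave 87.7% and 9.07%, and the exchange went 1.6% of the way, so it hardly takes part.

    partner + left-handed substrate → left-handed product (k = 0.150 M⁻¹ min⁻¹)
    partner + right-handed substrate → right-handed product (k = 0.0790 M⁻¹ min⁻¹)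
    left-handed substrate + racemization catalyst ⇌ right-handed substrate + racemization catalyst, rate k3*[racemization catalyst]*[left-handed substrate] forward; the back reaction follows from the equilibrium constant (k = 220 M⁻¹ min⁻¹)
    racemization catalyst → spent catalyst A (k = 0.100 min⁻¹)
    partner + precatalyst → racemization catalyst + spent reagent (k = 0.0300 M⁻¹ min⁻¹)
    racemization catalyst + impurity → spent catalyst B (k = 14000 M⁻¹ s⁻¹)

In the flask the racemization catalyst stood at 1.69% of the catalyst charged at 2.00 h. Against s of 2.03 from the beta readings, the flask's left-handed and right-handed substrate, with 4.9% and 20% of their charges left at 4.00 h, read 1.85. The neighbour with 0.060 M of partner had 40% and 61% of those charges left at 4.00 h, which reads 1.90.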